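**Plan**
- Retrosynthesis: the O1–C2 bond of ring C is cut first (Mitsunobu etherification). The two bonds that tie ring A to the chain, O1–C8a and C4–C4a, are then cut together (aryne insertion into the acyl C–O bond of a carboxylic acid), and last the C2–C3 bond (glycolate aldol).
- Enabling feature: ring A carries O1 on C8a and the C4 acyl carbon on the neighbouring C4a, with the C5 methoxy group flanking C4a. 3,5-Dimethoxybenzyne delivers this pattern when an oxygen nucleophile adds remote from the flanking methoxy group and the aryl anion beside it captures an acyl group.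
- Forward: the ring B aldehyde and a methoxyacetyl imide give a syn-aldol, then the silyl ether acid. The acid and the ring A silylaryl triflate are joined in the key step (no ring forms). Desilylation, closure of ring C and debenzylation follow.
- Stereochemistry: C3 (R) comes from the (R)-4-benzyloxazolidinone auxiliary in the boron aldol. The aldol also sets the carbinol centre (S, syn), which is inverted in the Mitsunobu closure to C2 (R), giving the 2,3-trans ring.

Key step: step 10

Assumption: flavanone numbering is used (O1, C2, C3, C4, C4a, C5–C8, C8a; ring B primed), the target is (2R,3R), i.e. 2,3-trans, and 3,5-dimethoxyphenol, 2-methoxyhydroquinone, (R)-4-benzyl-1,3-oxazolidin-2-one and methoxyacetyl chloride are taken as commercial.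

**Route**

Step 1
Reactants: 1 3,5-dimethoxyphenol
Product: 2 3,5-dimethoxyphenyl N-isopropylcarbamate
Conditions: i-PrNCO, Et3N (cat.), CH2Cl2, rt
Reagents that add atoms: isopropyl isocyanate, CC(C)N=C=O
Why: Base-catalysed addition of the phenol to the isocyanate (carbamoylation) should give the N-isopropyl carbamate, a strong ortho-directing group that can later be removed under mild base.

Step 2
Reactants: 2 3,5-dimethoxyphenyl N-isopropylcarbamate
Product: 6 3,5-dimethoxy-2-(trimethylsilyl)phenyl N-isopropylcarbamate, via N-silyl carbamate 3 (not isolated), via ortho-lithiated N-silyl carbamate 4 (not isolated), via N-silyl C-silyl carbamate 5 (not isolated)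
Conditions: TBSOTf, TMEDA, Et2O, 0 °C → rt; n-BuLi, TMEDA, −78 °C; TMSCl, −78 °C → rt; cold aq. NH4Cl
Reagents that add atoms: chlorotrimethylsilane, C[Si](C)(C)Cl
Why: Directed ortho-metalation, in which in situ N-silylation masks the N–H, the O-carbamate steers n-BuLi/TMEDA to C2 (flanked by carbamate and methoxy, and favoured over C4 between the two weaker methoxy directors), and TMSCl traps the aryllithium at −78 °C before an anionic Fries shift can set in, the labile N–Si bond being hydrolysed on mild work-up.

Step 3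
Reactants: 6 3,5-dimethoxy-2-(trimethylsilyl)phenyl N-isopropylcarbamate
Product: 8 3,5-dimethoxy-2-(trimethylsilyl)phenyl trifluoromethanesulfonate, via 3,5-dimethoxy-2-(trimethylsilyl)phenol 7 (not isolated)
Conditions: DBU, Et2NH, MeCN, 40 °C; then PhNTf2, rt
Reagents that add atoms: N-phenylbis(trifluoromethanesulfonimide), O=S(=O)(N(c1ccccc1)S(=O)(=O)C(F)(F)F)C(F)(F)F
Why: DBU-induced E1cB loss of isopropyl isocyanate (scavenged by Et2NH as the urea) frees the phenol, which PhNTf2 triflates in the same pot to the ortho-silylaryl triflate, the standard fluoride-triggered aryne precursor.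

Step 4
Reactants: 9 2-methoxyhydroquinone
Product: 10 1,4-bis(benzyloxy)-2-methoxybenzene
Conditions: BnBr, K2CO3, DMF, 60 °C, N2
Reagents that add atoms: benzyl bromide, BrCc1ccccc1
Why: Double Williamson etherification of both phenols with K2CO3 as base, run under nitrogen because the hydroquinone anion is air-sensitive.

Step 5
Reactants: 10 1,4-bis(benzyloxy)-2-methoxybenzene
Product: 12 2,5-bis(benzyloxy)-4-methoxybenzaldehyde, via aryl iminium salt 11 (not isolated)
Conditions: POCl3, DMF, 0 → 70 °C; then aq. NaOAc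
Reagents that add atoms: N,N-dimethylformamide, CN(C)C=O; water, O
Why: Vilsmeier–Haack formylation should go to the one unhindered position that is para to the methoxy group and ortho to a benzyloxy group (the pattern known for 1,2,4-trialkoxybenzenes), and benzyl ethers tolerate POCl3/DMF.

Step 6
Reactants: 13 (R)-4-benzyl-1,3-oxazolidin-2-one; 14 methoxyacetyl chloride
Product: 16 (R)-4-benzyl-3-(2-methoxyacetyl)-1,3-oxazolidin-2-one, via lithium oxazolidinide 15 (not isolated)
Conditions: n-BuLi, THF, −78 °C; then 14, −78 → 0 °C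
Reagents that add atoms: none
Why: N-Acylation of the lithiated oxazolidinone with an acid chloride at low temperature is the standard entry to glycolate imides.

Step 7
Reactants: 16 (R)-4-benzyl-3-(2-methoxyacetyl)-1,3-oxazolidin-2-one; 12 2,5-bis(benzyloxy)-4-methoxybenzaldehyde
Product: 19 (4R)-4-benzyl-3-[(2R,3S)-3-[2,5-bis(benzyloxy)-4-methoxyphenyl]-3-hydroxy-2-methoxypropanoyl]-1,3-oxazolidin-2-one, via Z boron enolate 17 (not isolated), via boron aldolate 18 (not isolated)
Conditions: Bu2BOTf, Et3N, CH2Cl2, −78 → 0 °C; 12, −78 → 0 °C; then pH 7 buffer, MeOH, 30% H2O2, 0 °C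
Reagents that add atoms: none
Why: Evans boron glycolate syn-aldol, in which the Z-enolate 17 reacts through a closed Zimmerman–Traxler chair with the auxiliary carbonyl turned away from the enolate oxygen, the benzyl group of the (R)-auxiliary blocking one enolate face so that the α-centre is set as 2R (auxiliary control) and the carbinol centre as 3S (syn, from the Z-enolate chair).

Step 8
Reactants: 19 (4R)-4-benzyl-3-[(2R,3S)-3-[2,5-bis(benzyloxy)-4-methoxyphenyl]-3-hydroxy-2-methoxypropanoyl]-1,3-oxazolidin-2-one
Product: 20 (4R)-4-benzyl-3-[(2R,3S)-3-[2,5-bis(benzyloxy)-4-methoxyphenyl]-3-[(tert-butyldimethylsilyl)oxy]-2-methoxypropanoyl]-1,3-oxazolidin-2-one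
Conditions: TBSOTf, 2,6-lutidine, CH2Cl2, −78 → 0 °C
Reagents that add atoms: tert-butyldimethylsilyl trifluoromethanesulfonate, CC(C)(C)[Si](C)(C)OS(=O)(=O)C(F)(F)F
Why: Silylation of the hindered benzylic alcohol with a silyl triflate and a non-nucleophilic base blocks retro-aldol cleavage and hides the hydroxyl from the aryne in step 10.

Step 9
Reactants: 20 (4R)-4-benzyl-3-[(2R,3S)-3-[2,5-bis(benzyloxy)-4-methoxyphenyl]-3-[(tert-butyldimethylsilyl)oxy]-2-methoxypropanoyl]-1,3-oxazolidin-2-one
Product: 22 (2R,3S)-3-[2,5-bis(benzyloxy)-4-methoxyphenyl]-3-[(tert-butyldimethylsilyl)oxy]-2-methoxypropanoic acid, via peroxy acid 21 (not isolated)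
Conditions: LiOH, 30% H2O2, THF/H2O, 0 °C; aq. Na2SO3; 1 M HCl to pH 3, 0 °C
Reagents that add atoms: hydrogen peroxide (as LiOOH), OO
Why: Hydroperoxide cleavage of the N-acyl oxazolidinone, in which LiOOH attacks the exocyclic carbonyl selectively even for a hindered acyl group, Na2SO3 reduces the peroxy acid 21, and the methoxy-bearing α-centre should not epimerise at 0 °C.

Step 10
Reactants: 22 (2R,3S)-3-[2,5-bis(benzyloxy)-4-methoxyphenyl]-3-[(tert-butyldimethylsilyl)oxy]-2-methoxypropanoic acid; 8 3,5-dimethoxy-2-(trimethylsilyl)phenyl trifluoromethanesulfonate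
Product: 26 (2R,3S)-3-[2,5-bis(benzyloxy)-4-methoxyphenyl]-3-[(tert-butyldimethylsilyl)oxy]-1-(2-hydroxy-4,6-dimethoxyphenyl)-2-methoxypropan-1-one, via caesium carboxylate 23 (not isolated), via 3,5-dimethoxybenzyne 24 (not isolated), via ortho-caesio aryl ester 25 (not isolated)
Conditions: 8 (1.5 equiv), CsF (4 equiv), THF, sealed tube, 110–125 °C
Reagents that add atoms: none
Why: Fluoride removes the trimethylsilyl group of 8 with loss of triflate to release 3,5-dimethoxybenzyne 24, the carboxylate 23 bonds through oxygen to the aryne carbon that becomes C8a, and the aryl anion 25 so formed at the future C4a attacks the neighbouring ester carbonyl in a 1,3 O-to-C acyl shift through a four-membered transition structure, the acid proton parked as bifluoride finally returning to the phenoxide oxygen. The closest known reaction type is the CsF-induced insertion of arynes into the acyl C–O bond of carboxylic acids in hot THF, which delivers ortho-hydroxyaryl ketones; here it is applied to a β-silyloxy α-methoxy acid. No ring is closed and no stereocentre is formed: both chain centres are carried through unchanged, the α-centre being shielded because the product sits largely as the salt of a doubly donor-substituted ortho-acyl phenol whose carbonyl acidifies the α-hydrogen only weakly. The step needs regioselective capture of the aryne and acyl shift in preference to protonation: the methoxy group beside the triple bond, by its inductive pull and the resulting distortion of the aryne, places the developing negative charge on the carbon next to it so that oxygen adds at the remote carbon, while aprotic THF, sparingly soluble CsF that keeps HF bound, and heat favour the intramolecular shift over intermolecular protonation. The hindered secondary silyl ether should survive because very little fluoride is in solution.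

Step 11
Reactants: 26 (2R,3S)-3-[2,5-bis(benzyloxy)-4-methoxyphenyl]-3-[(tert-butyldimethylsilyl)oxy]-1-(2-hydroxy-4,6-dimethoxyphenyl)-2-methoxypropan-1-one
Product: 27 (2R,3S)-3-[2,5-bis(benzyloxy)-4-methoxyphenyl]-3-hydroxy-1-(2-hydroxy-4,6-dimethoxyphenyl)-2-methoxypropan-1-one
Conditions: HF·pyridine, pyridine, THF, 0 °C → rt
Reagents that add atoms: none
Why: Fluoride-mediated cleavage of the Si–O bond under buffered, weakly acidic conditions avoids the free alkoxide that would trigger retro-aldol cleavage or E1cB dehydration of the β-hydroxy ketone.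

Step 12
Reactants: 27 (2R,3S)-3-[2,5-bis(benzyloxy)-4-methoxyphenyl]-3-hydroxy-1-(2-hydroxy-4,6-dimethoxyphenyl)-2-methoxypropan-1-one
Product: 29 (2R,3R)-2-[2,5-bis(benzyloxy)-4-methoxyphenyl]-3,5,7-trimethoxy-2,3-dihydro-4H-chromen-4-one, via alkoxyphosphonium phenoxide 28 (not isolated)
Conditions: PPh3, DIAD, THF, 0 °C → rt
Reagents that add atoms: none
Why: Intramolecular Mitsunobu etherification, in which the benzylic alcohol is activated as 28 and displaced by the ring A phenoxide in a 6-exo-tet closure with inversion, turning the 3S carbinol into C2 (R) trans to the C3 methoxy group, and even if some ionisation occurs at this donor-substituted benzylic carbon the fixed C3 centre still steers closure to the diequatorial trans ring.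

Step 13
Reactants: 29 (2R,3R)-2-[2,5-bis(benzyloxy)-4-methoxyphenyl]-3,5,7-trimethoxy-2,3-dihydro-4H-chromen-4-one
Product: 30 (2R,3R)-2-(2,5-dihydroxy-4-methoxyphenyl)-3,5,7-trimethoxy-2,3-dihydro-4H-chromen-4-one
Conditions: H2 (1 atm), 10% Pd/C, EtOAc, rt; filtration under Ar
Reagents that add atoms: none
Why: Catalytic hydrogenolysis of the two aryl benzyl ethers over Pd/C under neutral conditions should leave the methyl ethers, the ketone and the C2–O1 bond intact if stopped at full debenzylation, and no base is present that could open the 2'-hydroxyflavanone or epimerise C2 and C3.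

**Compound list**

1 | 3,5-dimethoxyphenol | COc1cc(O)cc(OC)c1 | starting material
2 | 3,5-dimethoxyphenyl N-isopropylcarbamate | COc1cc(OC)cc(OC(=O)NC(C)C)c1 | intermediate
3 | 3,5-dimethoxyphenyl N-(tert-butyldimethylsilyl)-N-isopropylcarbamate (not isolated) | COc1cc(OC)cc(OC(=O)N(C(C)C)[Si](C)(C)C(C)(C)C)c1 | intermediate
4 | [2-({[tert-butyl(dimethyl)silyl](isopropyl)carbamoyl}oxy)-4,6-dimethoxyphenyl]lithium (not isolated) | COc1cc(OC)c([Li])c(OC(=O)N(C(C)C)[Si](C)(C)C(C)(C)C)c1 | intermediate
5 | 3,5-dimethoxy-2-(trimethylsilyl)phenyl N-(tert-butyldimethylsilyl)-N-isopropylcarbamate (not isolated) | COc1cc(OC)c([Si](C)(C)C)c(OC(=O)N(C(C)C)[Si](C)(C)C(C)(C)C)c1 | intermediate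
6 | 3,5-dimethoxy-2-(trimethylsilyl)phenyl N-isopropylcarbamate | COc1cc(OC)c([Si](C)(C)C)c(OC(=O)NC(C)C)c1 | intermediate
7 | 3,5-dimethoxy-2-(trimethylsilyl)phenol (not isolated) | COc1cc(OC)c([Si](C)(C)C)c(O)c1 | intermediate
8 | 3,5-dimethoxy-2-(trimethylsilyl)phenyl trifluoromethanesulfonate | COc1cc(OC)c([Si](C)(C)C)c(OS(=O)(=O)C(F)(F)F)c1 | intermediate
9 | 2-methoxyhydroquinone (2-methoxybenzene-1,4-diol) | COc1cc(O)ccc1O | starting material
10 | 1,4-bis(benzyloxy)-2-methoxybenzene | COc1cc(OCc2ccccc2)ccc1OCc1ccccc1 | intermediate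
11 | N-[2,5-bis(benzyloxy)-4-methoxybenzylidene]-N-methylmethanaminium dichlorophosphate (not isolated) | COc1cc(OCc2ccccc2)c(C=[N+](C)C)cc1OCc1ccccc1.[O-]P(=O)(Cl)Cl | intermediate
12 | 2,5-bis(benzyloxy)-4-methoxybenzaldehyde | COc1cc(OCc2ccccc2)c(C=O)cc1OCc1ccccc1 | intermediate
13 | (R)-4-benzyl-1,3-oxazolidin-2-one | O=C1N[C@H](Cc2ccccc2)CO1 | starting material
14 | methoxyacetyl chloride | COCC(=O)Cl | starting material
15 | N-lithio derivative of (R)-4-benzyl-1,3-oxazolidin-2-one (not isolated) | [Li]N1C(=O)OC[C@H]1Cc1ccccc1 | intermediate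
16 | (R)-4-benzyl-3-(2-methoxyacetyl)-1,3-oxazolidin-2-one | COCC(=O)N1C(=O)OC[C@H]1Cc1ccccc1 | intermediate
17 | (R)-4-benzyl-3-[(Z)-1-[(dibutylboranyl)oxy]-2-methoxyethenyl]-1,3-oxazolidin-2-one (not isolated) | CO/C=C(\OB(CCCC)CCCC)N1C(=O)OC[C@H]1Cc1ccccc1 | intermediate
18 | O-dibutylboranyl derivative of aldol adduct 19 (boron aldolate, not isolated) | CCCCB(CCCC)O[C@@H](c1cc(OCc2ccccc2)c(OC)cc1OCc1ccccc1)[C@@H](OC)C(=O)N1C(=O)OC[C@H]1Cc1ccccc1 | intermediate
19 | (4R)-4-benzyl-3-[(2R,3S)-3-[2,5-bis(benzyloxy)-4-methoxyphenyl]-3-hydroxy-2-methoxypropanoyl]-1,3-oxazolidin-2-one | O[C@@H](c1cc(OCc2ccccc2)c(OC)cc1OCc1ccccc1)[C@@H](OC)C(=O)N1C(=O)OC[C@H]1Cc1ccccc1 | intermediate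
20 | (4R)-4-benzyl-3-[(2R,3S)-3-[2,5-bis(benzyloxy)-4-methoxyphenyl]-3-[(tert-butyldimethylsilyl)oxy]-2-methoxypropanoyl]-1,3-oxazolidin-2-one | CC(C)(C)[Si](C)(C)O[C@@H](c1cc(OCc2ccccc2)c(OC)cc1OCc1ccccc1)[C@@H](OC)C(=O)N1C(=O)OC[C@H]1Cc1ccccc1 | intermediate
21 | (2R,3S)-3-[2,5-bis(benzyloxy)-4-methoxyphenyl]-3-[(tert-butyldimethylsilyl)oxy]-2-methoxypropaneperoxoic acid (not isolated) | CC(C)(C)[Si](C)(C)O[C@@H](c1cc(OCc2ccccc2)c(OC)cc1OCc1ccccc1)[C@@H](OC)C(=O)OO | intermediate
22 | (2R,3S)-3-[2,5-bis(benzyloxy)-4-methoxyphenyl]-3-[(tert-butyldimethylsilyl)oxy]-2-methoxypropanoic acid | CC(C)(C)[Si](C)(C)O[C@@H](c1cc(OCc2ccccc2)c(OC)cc1OCc1ccccc1)[C@@H](OC)C(=O)O | intermediate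
23 | caesium (2R,3S)-3-[2,5-bis(benzyloxy)-4-methoxyphenyl]-3-[(tert-butyldimethylsilyl)oxy]-2-methoxypropanoate (not isolated) | CC(C)(C)[Si](C)(C)O[C@@H](c1cc(OCc2ccccc2)c(OC)cc1OCc1ccccc1)[C@@H](OC)C(=O)[O-].[Cs+] | intermediate
24 | 3,5-dimethoxybenzyne (1,2-didehydro-3,5-dimethoxybenzene, not isolated) | COC1=CC(OC)=CC#C1 | intermediate
25 | 2-caesio-3,5-dimethoxyphenyl (2R,3S)-3-[2,5-bis(benzyloxy)-4-methoxyphenyl]-3-[(tert-butyldimethylsilyl)oxy]-2-methoxypropanoate (not isolated) | CC(C)(C)[Si](C)(C)O[C@@H](c1cc(OCc2ccccc2)c(OC)cc1OCc1ccccc1)[C@@H](OC)C(=O)Oc1cc(OC)cc(OC)c1[Cs] | intermediate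
26 | (2R,3S)-3-[2,5-bis(benzyloxy)-4-methoxyphenyl]-3-[(tert-butyldimethylsilyl)oxy]-1-(2-hydroxy-4,6-dimethoxyphenyl)-2-methoxypropan-1-one | CC(C)(C)[Si](C)(C)O[C@@H](c1cc(OCc2ccccc2)c(OC)cc1OCc1ccccc1)[C@@H](OC)C(=O)c1c(O)cc(OC)cc1OC | intermediate
27 | (2R,3S)-3-[2,5-bis(benzyloxy)-4-methoxyphenyl]-3-hydroxy-1-(2-hydroxy-4,6-dimethoxyphenyl)-2-methoxypropan-1-one | O[C@@H](c1cc(OCc2ccccc2)c(OC)cc1OCc1ccccc1)[C@@H](OC)C(=O)c1c(O)cc(OC)cc1OC | intermediate
28 | O-triphenylphosphonio derivative of 27 at the benzylic oxygen, ring A phenoxide (zwitterion, not isolated) | c1ccc(cc1)[P+](c1ccccc1)(c1ccccc1)O[C@@H](c1cc(OCc2ccccc2)c(OC)cc1OCc1ccccc1)[C@@H](OC)C(=O)c1c([O-])cc(OC)cc1OC | intermediate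
29 | (2R,3R)-2-[2,5-bis(benzyloxy)-4-methoxyphenyl]-3,5,7-trimethoxy-2,3-dihydro-4H-chromen-4-one | COc1cc(OC)c2c(c1)O[C@H](c1cc(OCc3ccccc3)c(OC)cc1OCc1ccccc1)[C@@H](OC)C2=O | intermediate
30 | (2R,3R)-2-(2,5-dihydroxy-4-methoxyphenyl)-3,5,7-trimethoxy-2,3-dihydro-4H-chromen-4-one (CNP0281794.1) | COc1cc(OC)c2c(c1)O[C@H](c1cc(O)c(OC)cc1O)[C@@H](OC)C2=O | target

**Step count and risks**

Total: 13 steps. Longest linear sequence: 9 steps (steps 4, 5, 7, 8, 9, 10, 11, 12, 13, from 2-methoxyhydroquinone).

The three steps most likely to fail are, in order of risk, step 10, step 12 and step 2.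

First risk, step 10 (aryne insertion). The aryl anion may be protonated before the acyl group migrates, so that the chain ends as a plain aryl ester. Fluoride at 110–125 °C may also strip the silyl group, or the new ketone may enolise and lose the β-silyloxy group or epimerise at the α-carbon. The fallback for step 10 generates the same kind of ortho-metalated aryl ester at −95 °C by bromine–lithium exchange, with neither hot fluoride nor a proton source present. It sets out from 1 and 22. Ortho-selective bromination of 1 (NBS, catalytic i-Pr2NH, CH2Cl2, −78 → 0 °C) should give 2-bromo-3,5-dimethoxyphenol F1 as the isomer brominated next to the hydroxyl group. Esterification of this phenol with 22 (EDC·HCl, DMAP, CH2Cl2) should give 2-bromo-3,5-dimethoxyphenyl (2R,3S)-3-[2,5-bis(benzyloxy)-4-methoxyphenyl]-3-[(tert-butyldimethylsilyl)oxy]-2-methoxypropanoate F2 as the bromoaryl ester. Treatment with t-BuLi (2 equiv) in THF/Et2O at −95 °C should exchange bromine for lithium and give 2-lithio-3,5-dimethoxyphenyl (2R,3S)-3-[2,5-bis(benzyloxy)-4-methoxyphenyl]-3-[(tert-butyldimethylsilyl)oxy]-2-methoxypropanoate F3 as a transient aryllithium. This undergoes the same 1,3 O-to-C acyl shift (anionic Fries rearrangement triggered by halogen–metal exchange, a known route to ortho-hydroxyaryl ketones). Aqueous NH4Cl quench returns to the route at 26.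

Second risk, step 12 (Mitsunobu closure). The alkoxyphosphonium ion at this hindered, strongly donor-substituted benzylic carbon may ionise or eliminate instead of being displaced, leading to dehydration toward the α-methoxychalcone or to loss of stereocontrol at C2. The fallback for step 12 closes the ring under thermodynamic control and sets out from 27. Catalytic camphorsulfonic acid in CH2Cl2 at 0 °C generates the benzylic cation stabilised by the ortho- and para-alkoxy groups, and the ring A phenol traps it. Reversible re-ionisation of any cis isomer funnels the material to the diequatorial 2,3-trans chromanone, with the untouched C3 centre dictating C2. This arrives at 29 without any new compound.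

Third risk, step 2 (directed silylation). Lithiation may occur between the two methoxy groups (C4) instead of next to the carbamate, the carbamoyl group may migrate (anionic Fries) before silylation, or the very electron-rich arylsilane may suffer ipso-protodesilylation on work-up. The fallback for step 2 installs silicon by a bromine-triggered retro-Brook shift and sets out from 1. Ortho-bromination of 1 as described in the fallback for step 10 should give 2-bromo-3,5-dimethoxyphenol F1 once more. O-Silylation of it (HMDS, THF, reflux) should give (2-bromo-3,5-dimethoxyphenoxy)trimethylsilane F4 as the aryl silyl ether. Treatment with n-BuLi in THF at −100 °C causes bromine–lithium exchange and 1,3 O-to-C silyl migration, which should give lithium 3,5-dimethoxy-2-(trimethylsilyl)phenoxide F5 in solution. This is triflated in the same flask (Tf2O, −100 °C → rt) and rejoins the route at 8.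

**Further compounds**

F1 | step 10 | 2-bromo-3,5-dimethoxyphenol | COc1cc(O)c(Br)c(OC)c1
F2 | step 10 | 2-bromo-3,5-dimethoxyphenyl (2R,3S)-3-[2,5-bis(benzyloxy)-4-methoxyphenyl]-3-[(tert-butyldimethylsilyl)oxy]-2-methoxypropanoate | CC(C)(C)[Si](C)(C)O[C@@H](c1cc(OCc2ccccc2)c(OC)cc1OCc1ccccc1)[C@@H](OC)C(=O)Oc1cc(OC)cc(OC)c1Br
F3 | step 10 | 2-lithio-3,5-dimethoxyphenyl (2R,3S)-3-[2,5-bis(benzyloxy)-4-methoxyphenyl]-3-[(tert-butyldimethylsilyl)oxy]-2-methoxypropanoate | CC(C)(C)[Si](C)(C)O[C@@H](c1cc(OCc2ccccc2)c(OC)cc1OCc1ccccc1)[C@@H](OC)C(=O)Oc1cc(OC)cc(OC)c1[Li]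
F0 | step 12 | none | none
F4 | step 2 | (2-bromo-3,5-dimethoxyphenoxy)trimethylsilane | COc1cc(O[Si](C)(C)C)c(Br)c(OC)c1
F5 | step 2 | lithium 3,5-dimethoxy-2-(trimethylsilyl)phenoxide | COc1cc(OC)c([Si](C)(C)C)c(O[Li])c1
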